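**Slow start.** Slowness at the opening is the thing to watch in these runs.

| setting | larch | cedar | maple | oak | elm |
|---|---|---|---|---|---|
| starting material | 50.0 mM | 25.0 mM | 50.0 mM | 25.0 mM | 17.0 mM |
| catalyst | 0.500 mM | 0.500 mM | 0.750 mM | 0.500 mM | 1.00 mM |
| time |  |  |  |  | 92 s |

- larch run (time / s: [product] / mM): 15: 4.12; 31: 10.36; 46: 15.18; 61: 19.36; 77: 23.31; 92: 26.58
- cedar run (time / s: [product] / mM): 15: 2.16; 31: 5.09; 46: 7.35; 61: 9.92; 77: 11.51; 92: 13.50
- maple run (time / s: [product] / mM): 15: 6.14; 31: 14.08; 46: 20.71; 61: 26.24; 77: 30.68; 92: 34.43
- oak run (time / s: [product] / mM): 15: 1.90; 31: 5.01; 46: 7.58; 61: 9.75; 77: 11.67; 92: 13.69

(standard deviation of a reading: 0.2 mM)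

1. reaction order in [starting material] at the outset, round the charge of the larch run, defined at two percent of the starting material turned into product (one fixed amount of product, the same in the runs compared)
2. reaction order in [catalyst] at the outset, round the charge of the larch run, defined at two percent of the starting material turned into product
3. the cedar run starts with 25.0 mM less of starting material than the larch run, and with no product. Compared where both hold the same amount of starting material, once fifteen percent of what the cedar run was charged with has turned into product, is the cedar run faster, slower or alike (within a tenth)?
4. product in the elm run at 92 s, as a share of the starting material charged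
5. which of these the readings show (the substrate pairs with itself / the substrate is lost by itself / the product decays / the substrate kills the catalyst / the catalyst wakes slowly)

- Overall: starting material -> product, with catalyst as catalyst.
- Constant volume, constant temperature.
- An order is taken over about fifteen percent of the charge, up and down.

In the larch run the share of the charge turned per second was 0.00549 s⁻¹ up to 15 s, then 0.00780 s⁻¹ up to 31 s. That is faster, although less starting material remained. Later the charge stops mattering: at 92 s the larch run had turned 0.532 of its charge and the cedar run 0.540, though larch was charged with twice as much.

**Lost time.** So I replaced the waking curve by its mean: a flask in which nothing happens for a while, and after that the logarithm of the fraction left falls in a straight line. The slope of that line, pooled from the later readings and scaled to the larch run's catalyst, is 0.00912 s⁻¹. Dividing the pooled logarithm at the last reading by this slope and taking the answer from 92 s gives 6.86 s, my lost time (the induction period), the delay by which a run trails a flask whose catalyst was awake from the start. The error of this shortcut shows at the larch run's first reading: it gives 0.0715 of the charge where 0.0824 was read, so I used it for later times.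

**The ladder.** Fully awake, the larch run would make its two percent in 2.19 s, shorter than the lost time, so the orders asked for are taken while the catalyst is still waking, and I expect both below one. I put no figure of my own on them. The cedar run reaches the point of the comparison asked for between 15 s and 31 s, later than the lost time, and the larch run comes down even to the cedar run's charge after 77 s, later still, so I expect them alike. Slowest is the larch run's decay time, 110 s, longer than its last reading. For the elm run, scaling the slope to its catalyst, I reckoned 78.8%.

**The forecast.** It gave orders of 0.7 (0.55 to 0.88) and 0.7 (0.55 to 0.92), cedar alike, elm 79% (75.5% to 83%), and the verdict the catalyst wakes slowly: “Faster runs reach that point earlier, with less active catalyst”. It put the waking at about 5.5 s, where my lost time was 6.86 s.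

**The result.**

    active catalyst + starting material → product + active catalyst (17.90 M⁻¹ s⁻¹)
    catalyst → active catalyst (0.1750 s⁻¹)

The elm run gave 78.7%, with orders of 0.68 and 0.67, cedar alike at a ratio of 0.98, and the verdict the catalyst wakes slowly. A single power law through the runs, with best order 0.91, stayed 3.5 scatter widths from the readings. Put to the cedar run, the lost time plus the time to turn half of the charge gives 82.9 s, and the cedar run reached half at 83.2 s.

The runs were generated by integration with constants of no real substance.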